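Count amounts left, not amounts made. Each substrate is half of the racemic charge, so a product reading in percent of both, doubled, is the share of its own substrate used. What remains of that is the remainder f, provided no substrate was fed by the other.

all flasks: racemization catalyst 0.20 mM; precatalyst 70 µM

| charge | left-handed substrate | right-handed substrate | gas | remark | time |
|---|---|---|---|---|---|
| south | 0.040 M | 0.040 M | 1 mM (held) | run made earlier |  |
| flask | 0.020 M | 0.020 M | 1.0 mM (held) |  | 25 min |
south run (percent of the left-handed substrate and right-handed substrate together charged)

| time / min | left-handed product / % | right-handed product / % |
|---|---|---|
| 0.667 | 4.8 | 0.8 |
| 1.00 | 4.3 | 2.0 |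
| 2.00 | 12.4 | 5.0 |
| 4.00 | 26.0 | 11.2 |
| 8.00 | 44.9 | 14.7 |

(readings scatter by 1 percentage point)
* left-handed product and right-handed product together, in percent of the left-handed substrate and right-handed substrate charged together, at 25 min
* excess of left-handed product over right-handed product in the product at 25 min
* whether the exchange between left-handed substrate and right-handed substrate keeps pace with the reaction: how far the product's excess at 25 min gets from its value without exchange to its value with instant exchange (above 80% keeps pace, below 20% hardly takes part, else lags behind)
- free catalyst is single-handed; left-handed substrate and right-handed substrate are mirror images of each other, charged as a racemate, each of them at the stated concentration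
- at the start none of reagent is dissolved
- candidate steps: reagent + free catalyst + left-handed substrate -> free catalyst + left-handed product; reagent + free catalyst + right-handed substrate -> free catalyst + right-handed product; left-handed substrate + racemization catalyst <-> right-handed substrate + racemization catalyst; precatalyst <-> free catalyst; gas <-> reagent; 2 free catalyst <-> resting dimer
- an excess is the difference of the two amounts in percent of their sum
- an excess is below zero if the other one leads

Turn the question round and suppose the exchange took no part. Both product steps use the same free catalyst and reagent, and each is first order in its own substrate, so the ratio of the logarithms of the remainders would stay constant. Read it in the south run at 4.00 min: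

s = ln f(left) / ln f(right) = 2.89

This s is the selectivity factor as that supposition reads it. At 8.00 min the right-handed product gives f(right) = 70.6%, and then:

f(left) = f(right)^s = 36.5%

c(left-handed product) = 31.7%

The reading is 44.9%, higher than that by 13 percentage points against a scatter of 1 point, so the south run stands far from the opposite case. With instant exchange the two substrates stay equal, so the excess holds steady; the south run, taken as close to that case, reads 50.7% at 8.00 min, a reading with its scatter. I expect this flask, with the same 0.20 mM of racemization catalyst, near that value.

The forecast gives 93% converted, an excess of 44%, below my value, and exchange that keeps pace, since “racemization looks fast compared with reaction”.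

The flask gives 96.5%, an excess of 47.4%, and exchange that keeps pace, 96% of the way.

    reagent + free catalyst + left-handed substrate → free catalyst + left-handed product (k = 96000 /M²/s)
    reagent + free catalyst + right-handed substrate → free catalyst + right-handed product (k = 33000 /M²/s)
    left-handed substrate + racemization catalyst ⇌ right-handed substrate + racemization catalyst, rate k3*[racemization catalyst]*[left-handed substrate] forward; the back reaction follows from the equilibrium constant (k = 140 /M/s)
    precatalyst ⇌ free catalyst (K = 2.10, k = 0.0360 /s)
    gas ⇌ reagent, rate k5*(csat - [reagent]) (kL = 0.570 /s)
    2 free catalyst ⇌ resting dimer (K = 5600 /M, k = 160 /M/s)

In this flask at 25.0 min, 25.4% of right-handed product gives f(right) = 49.2%, so s allows 43.6% of left-handed product without exchange, and 71.1% stands there. The neighbouring flask, with 1.7 × 10⁻⁵ M of precatalyst, holds 16.2% of right-handed product at 25.0 min, so the same reckoning allows 33.9%. It holds 46.5% of left-handed product, with an excess of 48.4%.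

The numbers in the tables stem from a simulated flask from invented constants; the scatter is artificial.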